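**Plan**

- Retrosynthesis: the last bonds cut are the C2' O–prenyl bond and the O–Si bond at the C6' carbinol. Ring B is then taken apart completely along C5'–C6', C2'–C3', C4'–C5' and C1'–C2', leaving an α-diazo β-aryloxy enone that already holds the diaryl ether oxygen, plus methoxyacetylene.
- Enabling feature: in ring B (C1' O-aryl, C2' O-prenyl, C3' H, C4' OMe, C5' prenyl, C6' CH2OH) the oxygens on C2' and C4' are meta with C3'–H between them, and C5', C6', C1' follow in a row. This is the pattern left by a vinylketene (C2', C5', C6', C1') and an ynol ether (C3', C4').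
- Forward: ring A is bought and mono-prenylated. A three-carbon chloro enal from methyl 3-hydroxypropanoate is extended with the homoprenyl Grignard reagent, oxidised, joined to the ring-A phenol by vinylic substitution (the ether C–O bond is made at an sp2 CH, not at an arene) and diazotised.
- Ring B is the only ring formed; it arises in one photochemical benzannulation, which leaves C2'–OH free and C4' as OMe. O-prenylation and desilylation finish the route.
- Stereochemistry: the target has no stereocentre. The E enol ether of the diazo enone is set thermodynamically and disappears into ring B.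

Key step: step 12

Assumptions: methoxyacetylene is treated as not purchasable and is made in step 11. The vinyl chlorides of steps 4 to 8 are drawn with Cl cis to the silyloxymethyl group, but either geometry would serve, because the vinylic substitution re-sets the enol ether geometry.

**Route**

Step 1
Reactants: 1 methyl 2,6-dihydroxybenzoate
Product: 2 methyl 2-hydroxy-6-(3-methylbut-2-enyloxy)benzoate
Conditions: prenyl bromide (1.05 equiv), K2CO3 (1.1 equiv), acetone, 56 °C
Reagents that add atoms: prenyl bromide (1-bromo-3-methylbut-2-ene), CC(C)=CCBr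
Why: Williamson ether synthesis; once one hydroxyl is alkylated the other is held in a hydrogen bond to the ester carbonyl and is far less nucleophilic, so one equivalent of halide should stop at the monoether.

Step 2
Reactants: 3 methyl 3-hydroxypropanoate
Product: 4 methyl 3-(tert-butyldimethylsilyloxy)propanoate
Conditions: tert-butyldimethylsilyl chloride, imidazole, CH2Cl2, 0 → 20 °C
Reagents that add atoms: tert-butyldimethylsilyl chloride, CC(C)(C)[Si](C)(C)Cl
Why: Routine silylation of a primary alcohol; the silyl ether is kept until the last step so that no hydroxyl can capture the ketenes of step 12.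

Step 3
Reactants: 4 methyl 3-(tert-butyldimethylsilyloxy)propanoate
Product: 5 methyl 2-(tert-butyldimethylsilyloxymethyl)-3-hydroxyprop-2-enoate (enol form of the α-formyl ester)
Conditions: LiN(iPr)2 (1.1 equiv), THF, −78 °C; HCO2Me (3 equiv), −78 → 0 °C; aq. NH4Cl
Reagents that add atoms: methyl formate, COC=O
Why: Crossed Claisen condensation (formylation of an ester enolate), long used on 3-alkoxypropanoates; the product is drained off as its stabilised enolate, which also works against β-elimination of silanolate.

Step 4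
Reactants: 5 methyl 2-(tert-butyldimethylsilyloxymethyl)-3-hydroxyprop-2-enoate
Product: 6 methyl (2E)-3-chloro-2-(tert-butyldimethylsilyloxymethyl)prop-2-enoate
Conditions: Ph3PCl2 (1.2 equiv), Et3N (1.3 equiv), CH2Cl2, 0 → 20 °C
Reagents that add atoms: dichlorotriphenylphosphorane, ClP(Cl)(c1ccccc1)(c1ccccc1)c1ccccc1
Why: Appel-type deoxychlorination of a 1,3-dicarbonyl enol, in which the enol oxygen becomes an oxyphosphonium leaving group and chloride replaces it by addition–elimination under amine-buffered conditions that spare the silyl ether; the E isomer is expected to prevail.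

Step 5
Reactants: 6 methyl (2E)-3-chloro-2-(tert-butyldimethylsilyloxymethyl)prop-2-enoate
Product: 7 (2Z)-3-chloro-2-(tert-butyldimethylsilyloxymethyl)prop-2-en-1-ol
Conditions: iBu2AlH (2.3 equiv), CH2Cl2, −78 °C; aq. potassium sodium tartrate
Reagents that add atoms: none
Why: 1,2-Reduction of an α,β-unsaturated ester by iBu2AlH at low temperature should give the allylic alcohol without touching the vinyl chloride or the silyl ether (the descriptor changes to Z only through the priority rules).

Step 6
Reactants: 7 (2Z)-3-chloro-2-(tert-butyldimethylsilyloxymethyl)prop-2-en-1-ol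
Product: 8 (2E)-3-chloro-2-(tert-butyldimethylsilyloxymethyl)prop-2-enal
Conditions: MnO2 (15 equiv), CH2Cl2, 20 °C
Reagents that add atoms: none
Why: MnO2 oxidises primary allylic alcohols selectively to enals under neutral conditions.

Step 7
Reactants: 8 (2E)-3-chloro-2-(tert-butyldimethylsilyloxymethyl)prop-2-enal; 9 5-bromo-2-methylpent-2-ene
Product: 11 (1E)-1-chloro-2-(tert-butyldimethylsilyloxymethyl)-7-methylocta-1,6-dien-3-ol, via (4-methylpent-3-enyl)magnesium bromide 10 (not isolated)
Conditions: 9, Mg, THF, 20–40 °C; then 8, THF, −78 °C; aqueous quench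
Reagents that add atoms: magnesium, [Mg] (the metal of 10)
Why: Grignard 1,2-addition to an enal at low temperature; the new carbinol centre is formed racemic and is removed by the oxidation in step 8.

Step 8
Reactants: 11 (1E)-1-chloro-2-(tert-butyldimethylsilyloxymethyl)-7-methylocta-1,6-dien-3-ol
Product: 12 (1E)-1-chloro-2-(tert-butyldimethylsilyloxymethyl)-7-methylocta-1,6-dien-3-one
Conditions: Dess–Martin periodinane (1.2 equiv), CH2Cl2, 0 → 20 °C
Reagents that add atoms: none
Why: Dess–Martin oxidation of a secondary allylic alcohol to the enone under mild, non-basic conditions.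

Step 9
Reactants: 12 (1E)-1-chloro-2-(tert-butyldimethylsilyloxymethyl)-7-methylocta-1,6-dien-3-one; 2 methyl 2-hydroxy-6-(3-methylbut-2-enyloxy)benzoate
Product: 13 methyl 2-{[(1E)-2-(tert-butyldimethylsilyloxymethyl)-7-methyl-3-oxoocta-1,6-dienyl]oxy}-6-(3-methylbut-2-enyloxy)benzoate
Conditions: K2CO3 (1.5 equiv), DMF, 20 °C
Reagents that add atoms: none
Why: Nucleophilic vinylic substitution (conjugate addition of the phenoxide, then loss of chloride) on a β-chloro enone is the classical route to β-aryloxy enones; the E isomer with the aryloxy group trans to the carbonyl is the thermodynamic product, and the diaryl ether oxygen is installed without any arene C–O coupling.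

Step 10
Reactants: 13 methyl 2-{[(1E)-2-(tert-butyldimethylsilyloxymethyl)-7-methyl-3-oxoocta-1,6-dienyl]oxy}-6-(3-methylbut-2-enyloxy)benzoate
Product: 15 methyl 2-{[(1E)-2-(tert-butyldimethylsilyloxymethyl)-4-diazo-7-methyl-3-oxoocta-1,6-dienyl]oxy}-6-(3-methylbut-2-enyloxy)benzoate, via trifluoroacetyl diketone 14 (not isolated)
Conditions: LiN(SiMe3)2 (1.1 equiv), THF, −78 °C; CF3CO2CH2CF3 (1.2 equiv), −78 °C; 5% aq. HCl; crude 14, MsN3 (1.5 equiv), Et3N (1.5 equiv), H2O (1 equiv), MeCN, 20 °C
Reagents that add atoms: 2,2,2-trifluoroethyl trifluoroacetate, O=C(OCC(F)(F)F)C(F)(F)F (the trifluoroacetyl group of 14); methanesulfonyl azide, CS(=O)(=O)N=[N+]=[N-] (the two nitrogen atoms of 15)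
Why: Detrifluoroacetylative diazo transfer, in which the kinetic lithium enolate at C4 (the only enolisable position) is trifluoroacetylated and the resulting 1,3-diketone transfers to the sulfonyl azide with loss of the trifluoroacetyl group, a protocol made for base-sensitive enones.

Step 11
Reactants: 16 2-chloro-1,1-dimethoxyethane (chloroacetaldehyde dimethyl acetal)
Product: 18 methoxyacetylene, via sodium methoxyacetylide 17 (not isolated)
Conditions: NaNH2 (3 equiv), liquid NH3, −33 °C; then cold saturated aq. NaCl, −20 °C; distilled into a −78 °C trap and kept as a cold solution in ClCH2CH2Cl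
Reagents that add atoms: sodium amide, [Na+].[NH2-] (the sodium of 17)
Why: Twofold base-induced elimination (methanol, then HCl) from the chloro acetal gives the sodium alkynyl ether, the standard preparation of alkoxyacetylenes, and protonation with distillation delivers the volatile alkyne.

Step 12
Reactants: 15 methyl 2-{[(1E)-2-(tert-butyldimethylsilyloxymethyl)-4-diazo-7-methyl-3-oxoocta-1,6-dienyl]oxy}-6-(3-methylbut-2-enyloxy)benzoate; 18 methoxyacetylene
Product: 23 methyl 2-[2-(tert-butyldimethylsilyloxymethyl)-6-hydroxy-4-methoxy-3-(3-methylbut-2-enyl)phenoxy]-6-(3-methylbut-2-enyloxy)benzoate, via vinylketene 19 (not isolated), via 4-vinylcyclobutenone 20 (not isolated), via dienylketene 21 (not isolated), via cyclohexa-2,4-dienone 22 (not isolated)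
Conditions: 18 (4 equiv), ClCH2CH2Cl (0.05 M), hν (Pyrex, 300–350 nm), 0–5 °C, sealed vessel; then 80 °C, 2 h (any aryl ester formed by ketene capture of 23 is cleaved with K2CO3, MeOH, 20 °C)
Reagents that add atoms: none
Why: Proposed new method: light expels N2 and the alkenyl group migrates to the diazo carbon (Wolff rearrangement, forming C5'–C6') to give vinylketene 19, whose ketene carbon (C2') is attacked by the unsubstituted, nucleophilic carbon of methoxyacetylene in a [2+2] cycloaddition (C2'–C3' and C4'–C5') that closes the four-membered ring of 20, and four-electron electrocyclic opening of 20 gives dienylketene 21. The closest known reaction type is the Danheiser benzannulation in its photochemical Wolff form, established for alkyl-, aryl- and hetaryl-substituted α-diazo enones with alkoxy- and siloxyalkynes but not for an acyclic β-aryloxy enone. Ring B closes by thermal six-electron disrotatory electrocyclisation of 21 between the ketene carbon C2' and the aryloxy-bearing terminus C1', and 22 tautomerises to the C2' phenol. No stereocentre remains, since the quaternary carbon of 20 and the sp3 C1' of 22 are transient and lost on aromatisation. The step needs regioselectivity in the [2+2] addition, which the polarity of the ynol ether secures (OMe ends on C4' beside C5'), and it needs the Wolff shift to outrun 1,2-hydrogen migration in the carbene, for which direct irradiation at low temperature is chosen; the E enol ether keeps the aryloxy group on the outside of the cyclising triene.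

Step 13
Reactants: 23 methyl 2-[2-(tert-butyldimethylsilyloxymethyl)-6-hydroxy-4-methoxy-3-(3-methylbut-2-enyl)phenoxy]-6-(3-methylbut-2-enyloxy)benzoate
Product: 24 methyl 2-[2-(tert-butyldimethylsilyloxymethyl)-4-methoxy-3-(3-methylbut-2-enyl)-6-(3-methylbut-2-enyloxy)phenoxy]-6-(3-methylbut-2-enyloxy)benzoate
Conditions: prenyl bromide (1.3 equiv), K2CO3 (2 equiv), acetone, 40 °C
Reagents that add atoms: prenyl bromide (1-bromo-3-methylbut-2-ene), CC(C)=CCBr
Why: Williamson O-alkylation of the only free phenol, which the benzannulation delivers already distinguished from the C4' methyl ether.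

Step 14
Reactants: 24 methyl 2-[2-(tert-butyldimethylsilyloxymethyl)-4-methoxy-3-(3-methylbut-2-enyl)-6-(3-methylbut-2-enyloxy)phenoxy]-6-(3-methylbut-2-enyloxy)benzoate
Product: 25 methyl 2-[2-(hydroxymethyl)-4-methoxy-3-(3-methylbut-2-enyl)-6-(3-methylbut-2-enyloxy)phenoxy]-6-(3-methylbut-2-enyloxy)benzoate (CNP0500611.0)
Conditions: Bu4NF (1.2 equiv), THF, 0 °C; aq. NH4Cl
Reagents that add atoms: none
Why: Fluoride cleavage of the silyl ether frees the benzylic alcohol while the hindered methyl ester, the diaryl ether and the allyl aryl ethers are inert.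

**Compound list**

1 | methyl 2,6-dihydroxybenzoate | COC(=O)c1c(O)cccc1O | starting material
2 | methyl 2-hydroxy-6-(3-methylbut-2-enyloxy)benzoate | COC(=O)c1c(O)cccc1OCC=C(C)C | intermediate
3 | methyl 3-hydroxypropanoate | COC(=O)CCO | starting material
4 | methyl 3-(tert-butyldimethylsilyloxy)propanoate | COC(=O)CCO[Si](C)(C)C(C)(C)C | intermediate
5 | methyl 2-(tert-butyldimethylsilyloxymethyl)-3-hydroxyprop-2-enoate (enol form of methyl 2-formyl-3-(tert-butyldimethylsilyloxy)propanoate; tautomeric mixture, geometry not defined) | COC(=O)C(CO[Si](C)(C)C(C)(C)C)=CO | intermediate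
6 | methyl (2E)-3-chloro-2-(tert-butyldimethylsilyloxymethyl)prop-2-enoate | COC(=O)/C(CO[Si](C)(C)C(C)(C)C)=C/Cl | intermediate
7 | (2Z)-3-chloro-2-(tert-butyldimethylsilyloxymethyl)prop-2-en-1-ol | OC/C(CO[Si](C)(C)C(C)(C)C)=C/Cl | intermediate
8 | (2E)-3-chloro-2-(tert-butyldimethylsilyloxymethyl)prop-2-enal | O=C/C(CO[Si](C)(C)C(C)(C)C)=C/Cl | intermediate
9 | 5-bromo-2-methylpent-2-ene | CC(C)=CCCBr | starting material
10 | (4-methylpent-3-enyl)magnesium bromide (formed in the flask, not isolated) | CC(C)=CCC[Mg]Br | intermediate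
11 | (1E)-1-chloro-2-(tert-butyldimethylsilyloxymethyl)-7-methylocta-1,6-dien-3-ol (racemic) | Cl/C=C(\CO[Si](C)(C)C(C)(C)C)C(O)CCC=C(C)C | intermediate
12 | (1E)-1-chloro-2-(tert-butyldimethylsilyloxymethyl)-7-methylocta-1,6-dien-3-one | Cl/C=C(\CO[Si](C)(C)C(C)(C)C)C(=O)CCC=C(C)C | intermediate
13 | methyl 2-{[(1E)-2-(tert-butyldimethylsilyloxymethyl)-7-methyl-3-oxoocta-1,6-dienyl]oxy}-6-(3-methylbut-2-enyloxy)benzoate | COC(=O)c1c(OCC=C(C)C)cccc1O/C=C(\CO[Si](C)(C)C(C)(C)C)C(=O)CCC=C(C)C | intermediate
14 | methyl 2-{[(1E)-2-(tert-butyldimethylsilyloxymethyl)-7-methyl-3-oxo-4-(trifluoroacetyl)octa-1,6-dienyl]oxy}-6-(3-methylbut-2-enyloxy)benzoate (used crude, not isolated; racemic) | COC(=O)c1c(OCC=C(C)C)cccc1O/C=C(\CO[Si](C)(C)C(C)(C)C)C(=O)C(CC=C(C)C)C(=O)C(F)(F)F | intermediate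
15 | methyl 2-{[(1E)-2-(tert-butyldimethylsilyloxymethyl)-4-diazo-7-methyl-3-oxoocta-1,6-dienyl]oxy}-6-(3-methylbut-2-enyloxy)benzoate | COC(=O)c1c(OCC=C(C)C)cccc1O/C=C(\CO[Si](C)(C)C(C)(C)C)C(=O)C(=[N+]=[N-])CC=C(C)C | intermediate
16 | 2-chloro-1,1-dimethoxyethane (chloroacetaldehyde dimethyl acetal) | COC(CCl)OC | starting material
17 | sodium methoxyacetylide (formed in the flask, not isolated) | [Na+].[C-]#COC | intermediate
18 | methoxyacetylene (methoxyethyne) | COC#C | intermediate
19 | methyl 2-{[(1Z)-2-(tert-butyldimethylsilyloxymethyl)-3-(3-methylbut-2-enyl)-4-oxobuta-1,3-dienyl]oxy}-6-(3-methylbut-2-enyloxy)benzoate (vinylketene, not isolated) | COC(=O)c1c(OCC=C(C)C)cccc1O/C=C(\CO[Si](C)(C)C(C)(C)C)C(CC=C(C)C)=C=O | intermediate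
20 | methyl 2-{[(1Z)-3-(tert-butyldimethylsilyloxy)-2-[2-methoxy-1-(3-methylbut-2-enyl)-4-oxocyclobut-2-enyl]prop-1-enyl]oxy}-6-(3-methylbut-2-enyloxy)benzoate (4-vinylcyclobutenone, racemic, not isolated) | COC(=O)c1c(OCC=C(C)C)cccc1O/C=C(\CO[Si](C)(C)C(C)(C)C)C1(CC=C(C)C)C(=O)C=C1OC | intermediate
21 | methyl 2-{[(1Z,3E)-2-(tert-butyldimethylsilyloxymethyl)-4-methoxy-3-(3-methylbut-2-enyl)-6-oxohexa-1,3,5-trienyl]oxy}-6-(3-methylbut-2-enyloxy)benzoate (dienylketene, not isolated) | COC(=O)c1c(OCC=C(C)C)cccc1O/C=C(\CO[Si](C)(C)C(C)(C)C)/C(CC=C(C)C)=C(OC)\C=C=O | intermediate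
22 | methyl 2-{[2-(tert-butyldimethylsilyloxymethyl)-4-methoxy-3-(3-methylbut-2-enyl)-6-oxocyclohexa-2,4-dienyl]oxy}-6-(3-methylbut-2-enyloxy)benzoate (racemic, not isolated) | COC(=O)c1c(OCC=C(C)C)cccc1OC1C(=O)C=C(OC)C(CC=C(C)C)=C1CO[Si](C)(C)C(C)(C)C | intermediate
23 | methyl 2-[2-(tert-butyldimethylsilyloxymethyl)-6-hydroxy-4-methoxy-3-(3-methylbut-2-enyl)phenoxy]-6-(3-methylbut-2-enyloxy)benzoate | COC(=O)c1c(OCC=C(C)C)cccc1Oc1c(O)cc(OC)c(CC=C(C)C)c1CO[Si](C)(C)C(C)(C)C | intermediate
24 | methyl 2-[2-(tert-butyldimethylsilyloxymethyl)-4-methoxy-3-(3-methylbut-2-enyl)-6-(3-methylbut-2-enyloxy)phenoxy]-6-(3-methylbut-2-enyloxy)benzoate | COC(=O)c1c(OCC=C(C)C)cccc1Oc1c(OCC=C(C)C)cc(OC)c(CC=C(C)C)c1CO[Si](C)(C)C(C)(C)C | intermediate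
25 | methyl 2-[2-(hydroxymethyl)-4-methoxy-3-(3-methylbut-2-enyl)-6-(3-methylbut-2-enyloxy)phenoxy]-6-(3-methylbut-2-enyloxy)benzoate | COC(=O)c1c(OCC=C(C)C)cccc1Oc1c(OCC=C(C)C)cc(OC)c(CC=C(C)C)c1CO | target

**Step count and risks**

Total steps: 14. Longest linear sequence: 12 steps (from 3 through steps 2–10 and 12–14 to 25).

Steps most likely to fail:

1. Step 12 (new for this substrate class). The benzoate and aryl enol ether chromophores may take up light and the enol ether may photoisomerise, so that the aryloxy group points into the triene and the six-electron closure stalls. The carbene may also undergo 1,2-hydrogen shift instead of the Wolff shift, or the push–pull dienylketene may shed aryloxide. The fallback uses known reactions only, sets out from chloro enone 12 and makes the diaryl ether after ring B.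
   - Reductive dechlorination of 12 (Zn–Ag couple, MeOH) gives 2-(tert-butyldimethylsilyloxymethyl)-7-methylocta-1,6-dien-3-one F1.
   - The diazo transfer of step 10, through the trifluoroacetyl diketone F2, gives the diazo enone F3, a 2-substituted vinyl diazo ketone of the kind for which the photochemical benzannulation with alkoxyalkynes is established.
   - Irradiation of F3 with 18 as in step 12 should give 3-(tert-butyldimethylsilyloxymethyl)-5-methoxy-4-(3-methylbut-2-enyl)phenol F4.
   - Bromination with N-bromosuccinimide (CH2Cl2, −78 °C) is expected ortho to the hydroxyl and para to the methoxy group (the future C1') to give the bromophenol F5.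
   - O-Prenylation (prenyl bromide, K2CO3) gives the aryl bromide F6, and an Ullmann diaryl ether coupling of F6 with phenol 2 (CuI, N,N-dimethylglycine, Cs2CO3, dioxane, 100 °C) comes back to the route at 24.

2. Step 10. Nucleophiles present during enolate acylation and transfer (the amide base, trifluoroethoxide, aqueous amine) may attack the β-carbon of the vinylogous aryl ester and expel the ring-A phenoxide. The fallback builds the activating acyl group in by C–C bond formation, so that the vinylogous ester never meets a strong base; it sets out from enal 8 and phenol 2.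
   - Vinylic substitution as in step 9 gives methyl 2-{[(1E)-2-(tert-butyldimethylsilyloxymethyl)-3-oxoprop-1-enyl]oxy}-6-(3-methylbut-2-enyloxy)benzoate F7.
   - The lithium enolate of 5-methyl-1-phenylhex-4-en-1-one F8 (from acetophenone, LiN(iPr)2 and prenyl bromide) adds to the aldehyde at −78 °C to give the aldol F9.
   - Dess–Martin oxidation gives the 2-substituted 1,3-diketone F10.
   - Debenzoylative diazo transfer (4-nitrobenzenesulfonyl azide, DBU, CH2Cl2, 0 °C) removes the benzoyl group and comes back to the route at 15.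

3. Step 3. The lithium ester enolate may lose silanolate by β-elimination before it captures the formate, or the formyl ester may be deformylated on work-up. The fallback sets out from 4 and avoids a stoichiometric enolate.
   - Heating 4 with tert-butoxybis(dimethylamino)methane (neat, 90 °C) gives methyl (2E)-3-(dimethylamino)-2-(tert-butyldimethylsilyloxymethyl)prop-2-enoate F11.
   - Brief two-phase hydrolysis (cold dilute aq. HCl, Et2O) comes back to the route at 5.

**Further compounds**

F1 | step 12 | 2-(tert-butyldimethylsilyloxymethyl)-7-methylocta-1,6-dien-3-one | C=C(CO[Si](C)(C)C(C)(C)C)C(=O)CCC=C(C)C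
F2 | step 12 | 2-(tert-butyldimethylsilyloxymethyl)-7-methyl-4-(trifluoroacetyl)octa-1,6-dien-3-one | C=C(CO[Si](C)(C)C(C)(C)C)C(=O)C(CC=C(C)C)C(=O)C(F)(F)F
F3 | step 12 | 4-diazo-2-(tert-butyldimethylsilyloxymethyl)-7-methylocta-1,6-dien-3-one | C=C(CO[Si](C)(C)C(C)(C)C)C(=O)C(=[N+]=[N-])CC=C(C)C
F4 | step 12 | 3-(tert-butyldimethylsilyloxymethyl)-5-methoxy-4-(3-methylbut-2-enyl)phenol | Oc1cc(OC)c(CC=C(C)C)c(CO[Si](C)(C)C(C)(C)C)c1
F5 | step 12 | 2-bromo-3-(tert-butyldimethylsilyloxymethyl)-5-methoxy-4-(3-methylbut-2-enyl)phenol | Oc1cc(OC)c(CC=C(C)C)c(CO[Si](C)(C)C(C)(C)C)c1Br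
F6 | step 12 | {[2-bromo-5-methoxy-6-(3-methylbut-2-enyl)-3-(3-methylbut-2-enyloxy)phenyl]methoxy}(tert-butyl)dimethylsilane | CC(C)=CCOc1cc(OC)c(CC=C(C)C)c(CO[Si](C)(C)C(C)(C)C)c1Br
F7 | step 10 | methyl 2-{[(1E)-2-(tert-butyldimethylsilyloxymethyl)-3-oxoprop-1-enyl]oxy}-6-(3-methylbut-2-enyloxy)benzoate | COC(=O)c1c(OCC=C(C)C)cccc1O/C=C(\CO[Si](C)(C)C(C)(C)C)C=O
F8 | step 10 | 5-methyl-1-phenylhex-4-en-1-one | CC(C)=CCCC(=O)c1ccccc1
F9 | step 10 | methyl 2-{[(1E)-4-benzoyl-2-(tert-butyldimethylsilyloxymethyl)-3-hydroxy-7-methylocta-1,6-dienyl]oxy}-6-(3-methylbut-2-enyloxy)benzoate (mixture of diastereomers) | COC(=O)c1c(OCC=C(C)C)cccc1O/C=C(\CO[Si](C)(C)C(C)(C)C)C(O)C(CC=C(C)C)C(=O)c1ccccc1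
F10 | step 10 | methyl 2-{[(1E)-4-benzoyl-2-(tert-butyldimethylsilyloxymethyl)-7-methyl-3-oxoocta-1,6-dienyl]oxy}-6-(3-methylbut-2-enyloxy)benzoate (racemic) | COC(=O)c1c(OCC=C(C)C)cccc1O/C=C(\CO[Si](C)(C)C(C)(C)C)C(=O)C(CC=C(C)C)C(=O)c1ccccc1
F11 | step 3 | methyl (2E)-3-(dimethylamino)-2-(tert-butyldimethylsilyloxymethyl)prop-2-enoate | COC(=O)/C(CO[Si](C)(C)C(C)(C)C)=C/N(C)C
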